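**Retrosynthetic overview** (side chain numbered C1′, benzylic, to C16′)
1. Last step: unmask the C12′ ketone from a 2‑prenyl‑1,3‑dithiane, so the epimerisable C11′ centre and the β,γ‑unsaturated ketone never meet base or organometallics.
2. C1′–C2′ bond and C3′ methyl: Zr‑catalysed methylalumination of a terminal alkyne, then direct capture of the alkenylalane by an ortho‑quinone methide from a salicyl alcohol (new step; gives the free phenol without a protecting group).
3. C4′–C5′ bond and C5′ (R): chiral phosphoric acid‑catalysed propargylboration of an enal (metal‑free asymmetric key step).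
4. C12′–C13′: Corey–Seebach prenylation of the dithiane. C11′ (R): Ru‑BINAP hydrogenation of 8‑hydroxygeranyl acetate (first stereocentre, from achiral geranyl acetate).
5. Rings: none is built for the target. The arene is bought; the only ring formed is the temporary dithiane (step 4), opened in step 10.

Assumption: the senses of induction in steps 2 and 7 are assigned by analogy (geraniol hydrogenation; benzaldehyde and cinnamaldehyde allyl‑ and propargylboration) and the mirror‑image catalyst is used if a Mosher assay shows the opposite.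

**Step 1**
Reactants: 1 geranyl acetate [(2E)-3,7-dimethylocta-2,6-dien-1-yl acetate]
Product: 2 (2E,6E)-8-hydroxy-3,7-dimethylocta-2,6-dien-1-yl acetate
Conditions: SeO2 (0.3 equiv), t-BuOOH (3 equiv), salicylic acid (0.1 equiv), CH2Cl2, rt, 24 h
Reagents that add atoms: selenium dioxide O=[Se]=O; tert-butyl hydroperoxide CC(C)(C)OO
Why: Riley allylic oxidation (ene reaction then [2,3]-sigmatropic shift, catalytic Sharpless variant) attacks only the E‑methyl of the electron‑rich terminal isopropylidene, because the acetate deactivates the 2,3‑alkene, and gives the (6E)-allylic alcohol; no stereocentre is formed.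

**Step 2**
Reactants: 2 (2E,6E)-8-hydroxy-3,7-dimethylocta-2,6-dien-1-yl acetate
Product: 3 (2E,7R)-8-hydroxy-3,7-dimethyloct-2-en-1-yl acetate
Conditions: H2 (100 atm), Ru(OAc)2[(R)-BINAP] (1 mol%), MeOH, rt
Reagents that add atoms: none
Why: Noyori hydroxyl‑directed asymmetric hydrogenation reduces only the alkene that carries the free allylic OH (the allylic acetate alkene cannot chelate Ru) and sets C7 (later C11′) as R; (R)-BINAP, which turns geraniol into (S)-citronellol, delivers H2 to the same face here, which for an (E)-2-methyl allylic alcohol gives 7R.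

**Step 3**
Reactants: 3 (2E,7R)-8-hydroxy-3,7-dimethyloct-2-en-1-yl acetate
Product: 4 (2E,7R)-3,7-dimethyl-8-oxooct-2-en-1-yl acetate
Conditions: TEMPO (0.1 equiv), PhI(OAc)2 (1.1 equiv), CH2Cl2, rt; used crude at once
Reagents that add atoms: none
Why: TEMPO/PhI(OAc)2 oxoammonium oxidation stops at the aldehyde under non‑basic conditions, so the α‑methyl stereocentre is not epimerised.

**Step 4**
Reactants: 4 (2E,7R)-3,7-dimethyl-8-oxooct-2-en-1-yl acetate
Product: 5 (2E,7R)-7-(1,3-dithian-2-yl)-3-methyloct-2-en-1-yl acetate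
Conditions: HS(CH2)3SH (1.2 equiv), BF3·OEt2 (0.3 equiv), CH2Cl2, −40 °C
Reagents that add atoms: propane-1,3-dithiol SCCCS
Why: Lewis acid‑catalysed thioacetalisation outruns enolisation at −40 °C, keeps 7R, and turns the aldehyde carbon (later C12′) into a masked acyl anion that also protects the neighbouring centre from epimerisation in all later steps.

**Step 5**
Reactants: 5 (2E,7R)-7-(1,3-dithian-2-yl)-3-methyloct-2-en-1-yl acetate
Product: 7 (2E,7R)-3-methyl-7-[2-(3-methylbut-2-en-1-yl)-1,3-dithian-2-yl]oct-2-en-1-ol, via dilithiated dithiane alkoxide 6 (not isolated)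
Conditions: n-BuLi (3.3 equiv), THF, −78 to −20 °C, 3 h; prenyl bromide (1.2 equiv), −78 to 0 °C; H2O
Reagents that add atoms: prenyl bromide (1-bromo-3-methylbut-2-ene) CC(C)=CCBr
Why: Corey–Seebach umpolung: two equivalents of n-BuLi cleave the acetate (ester to tertiary alkoxide), the third lithiates C2 of the dithiane, and the soft carbanion attacks prenyl bromide by SN2 at the primary carbon to give the linear prenyl unit (C13′–C16′); the adjacent stereocentre has no acidic hydrogen and is untouched.

**Step 6**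
Reactants: 7 (2E,7R)-3-methyl-7-[2-(3-methylbut-2-en-1-yl)-1,3-dithian-2-yl]oct-2-en-1-ol
Product: 8 (2E,7R)-3-methyl-7-[2-(3-methylbut-2-en-1-yl)-1,3-dithian-2-yl]oct-2-enal
Conditions: MnO2 (15 equiv), CH2Cl2, rt
Reagents that add atoms: none
Why: MnO2 oxidises only the primary allylic alcohol to the (E)-enal and leaves the dithiane and the alkenes alone.

**Step 7**
Reactants: 8 (2E,7R)-3-methyl-7-[2-(3-methylbut-2-en-1-yl)-1,3-dithian-2-yl]oct-2-enal
Product: 9 (4R,5E,10R)-6-methyl-10-[2-(3-methylbut-2-en-1-yl)-1,3-dithian-2-yl]undec-5-en-1-yn-4-ol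
Conditions: allenyl-Bpin (1.5 equiv), (R)-TRIP (10 mol%), 4 Å MS, toluene, −10 °C, 72 h; aq. NaHCO3
Reagents that add atoms: allenylboronic acid pinacol ester C=C=CB1OC(C)(C)C(C)(C)O1
Why: Chiral phosphoric acid‑catalysed propargylboration (metal‑free; closed six‑membered SE2′ transition state in which the catalyst binds the boronate oxygen and the formyl hydrogen) adds the propargyl unit to the re face of the enal with (R)-TRIP, which gives the 4R carbinol (later C5′); the ketone carbon is masked, so only the aldehyde reacts.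

**Step 8**
Reactants: 10 4-methoxy-2-methylphenol
Product: 11 2-(hydroxymethyl)-4-methoxy-6-methylphenol
Conditions: CH2O (37% aq., 2 equiv), NaOH (1.0 equiv), H2O, 5 °C to rt, 24 h; then AcOH
Reagents that add atoms: formaldehyde C=O
Why: Lederer–Manasse hydroxymethylation: the phenoxide adds to formaldehyde at the only free ortho position (para is blocked by OMe, the other ortho by Me).

**Step 9**
Reactants: 9 (4R,5E,10R)-6-methyl-10-[2-(3-methylbut-2-en-1-yl)-1,3-dithian-2-yl]undec-5-en-1-yn-4-ol; 11 2-(hydroxymethyl)-4-methoxy-6-methylphenol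
Product: 14 2-{(2E,5R,6E,11R)-5-hydroxy-3,7-dimethyl-11-[2-(3-methylbut-2-en-1-yl)-1,3-dithian-2-yl]dodeca-2,6-dien-1-yl}-4-methoxy-6-methylphenol, via alkenyldimethylalane 12 (not isolated), via ortho-quinone methide 13 (not isolated)
Conditions: Me3Al (3.5 equiv), Cp2ZrCl2 (0.3 equiv), CH2Cl2, 0 °C to rt, 12 h; then 11 (1.5 equiv, premixed with Me3Al (2.0 equiv), CH2Cl2, −20 °C), −20 to 35 °C; aq. potassium sodium tartrate (KNaC4H4O6)
Reagents that add atoms: trimethylaluminium C[Al](C)C
Why: Proposed new method: Zr‑catalysed syn‑methylalumination (Negishi carboalumination, known) gives the (E)-2-methylalkenylalane 12 with Me and Al cis; salicyl alcohol 11, held as its bis(dimethylaluminium) phenoxide–alkoxide, loses the benzylic oxygen as an Al–O–Al unit to give the aluminium‑bound ortho‑quinone methide 13 (a vinylogous oxocarbenium ion), and the alkenyl group of 12 is delivered to its exocyclic CH2 with retention at the sp2 carbon (alkenyl transfers faster than methyl), which makes the C1′–C2′ bond, fixes the 2′E alkene and frees the phenol on work‑up; the closest known reactions are the uncatalysed alkylation of alkenylalanes by chloromethyl ethers (oxocarbenium capture) and the 1,4‑addition of Grignard reagents and alkenylboronates to ortho‑quinone methides; no stereocentre is touched.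

**Step 10**
Reactants: 14 2-{(2E,5R,6E,11R)-5-hydroxy-3,7-dimethyl-11-[2-(3-methylbut-2-en-1-yl)-1,3-dithian-2-yl]dodeca-2,6-dien-1-yl}-4-methoxy-6-methylphenol
Product: 15 2-[(2E,5R,6E,11R)-5-hydroxy-3,7,11,15-tetramethyl-12-oxohexadeca-2,6,14-trien-1-yl]-4-methoxy-6-methylphenol (target)
Conditions: MeI (15 equiv), CaCO3 (5 equiv), MeCN/H2O 4:1, 40 °C, dark
Reagents that add atoms: water O
Why: Alkylative dithiane hydrolysis (S‑methylation, then water attacks the thionium ion) at near‑neutral pH unveils the ketone last, so 11′R is not epimerised and the 14′,15′‑alkene does not move into conjugation; no oxidant is used, so the phenol and the allylic alcohol survive.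

**Compound list**
1 | geranyl acetate, (2E)-3,7-dimethylocta-2,6-dien-1-yl acetate | CC(=O)OC/C=C(\C)CCC=C(C)C | starting material
2 | (2E,6E)-8-hydroxy-3,7-dimethylocta-2,6-dien-1-yl acetate | CC(=O)OC/C=C(\C)CC/C=C(\C)CO | intermediate
3 | (2E,7R)-8-hydroxy-3,7-dimethyloct-2-en-1-yl acetate | CC(=O)OC/C=C(\C)CCC[C@@H](C)CO | intermediate
4 | (2E,7R)-3,7-dimethyl-8-oxooct-2-en-1-yl acetate | CC(=O)OC/C=C(\C)CCC[C@@H](C)C=O | intermediate
5 | (2E,7R)-7-(1,3-dithian-2-yl)-3-methyloct-2-en-1-yl acetate | CC(=O)OC/C=C(\C)CCC[C@@H](C)C1SCCCS1 | intermediate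
6 | lithium (2E,7R)-7-(2-lithio-1,3-dithian-2-yl)-3-methyloct-2-en-1-olate | [Li]OC/C=C(\C)CCC[C@@H](C)C1([Li])SCCCS1 | intermediate (not isolated)
7 | (2E,7R)-3-methyl-7-[2-(3-methylbut-2-en-1-yl)-1,3-dithian-2-yl]oct-2-en-1-ol | OC/C=C(\C)CCC[C@@H](C)C1(CC=C(C)C)SCCCS1 | intermediate
8 | (2E,7R)-3-methyl-7-[2-(3-methylbut-2-en-1-yl)-1,3-dithian-2-yl]oct-2-enal | O=C/C=C(\C)CCC[C@@H](C)C1(CC=C(C)C)SCCCS1 | intermediate
9 | (4R,5E,10R)-6-methyl-10-[2-(3-methylbut-2-en-1-yl)-1,3-dithian-2-yl]undec-5-en-1-yn-4-ol | C#CC[C@@H](O)/C=C(\C)CCC[C@@H](C)C1(CC=C(C)C)SCCCS1 | intermediate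
10 | 4-methoxy-2-methylphenol | COc1ccc(O)c(C)c1 | starting material
11 | 2-(hydroxymethyl)-4-methoxy-6-methylphenol | COc1cc(C)c(O)c(CO)c1 | intermediate
12 | dimethylaluminium (1E,4R,5E,10R)-1-(dimethylalumanyl)-2,6-dimethyl-10-[2-(3-methylbut-2-en-1-yl)-1,3-dithian-2-yl]undeca-1,5-dien-4-olate | C[Al](C)/C=C(\C)C[C@@H](O[Al](C)C)/C=C(\C)CCC[C@@H](C)C1(CC=C(C)C)SCCCS1 | intermediate (not isolated)
13 | 4-methoxy-2-methyl-6-methylidenecyclohexa-2,4-dien-1-one (ortho-quinone methide, aluminium-bound) | C=C1C=C(OC)C=C(C)C1=O | intermediate (not isolated)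
14 | 2-{(2E,5R,6E,11R)-5-hydroxy-3,7-dimethyl-11-[2-(3-methylbut-2-en-1-yl)-1,3-dithian-2-yl]dodeca-2,6-dien-1-yl}-4-methoxy-6-methylphenol | COc1cc(C)c(O)c(C/C=C(\C)C[C@@H](O)/C=C(\C)CCC[C@@H](C)C2(CC=C(C)C)SCCCS2)c1 | intermediate
15 | 2-[(2E,5R,6E,11R)-5-hydroxy-3,7,11,15-tetramethyl-12-oxohexadeca-2,6,14-trien-1-yl]-4-methoxy-6-methylphenol | COc1cc(C)c(O)c(C/C=C(\C)C[C@@H](O)/C=C(\C)CCC[C@@H](C)C(=O)CC=C(C)C)c1 | target

**Step count**
Total: 10 steps (9 on the main line from 1, plus 1 for the aryl piece 11). Longest linear sequence: 9 steps (1 to 15 through steps 1–7, 9 and 10).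

**Three steps most likely to fail**

Step 9 (the new alkenylalane / ortho‑quinone methide coupling). Methyl transfer from aluminium, slow ionisation of the aluminated salicyl alcohol, or protonolysis of the alkenyl–Al bond could win. The fallback uses known chemistry; it sets out from 9 and 11 and comes back at 14. Treat 11 with acetyl chloride to obtain 2-(chloromethyl)-4-methoxy-6-methylphenyl acetate F3. Make alkenylalane 12 from 9 exactly as above and cross‑couple it with F3 under zerovalent nickel catalysis (NiCl2(PPh3)2 reduced with n-BuLi, THF, rt; the established alkenylalane–benzylic chloride coupling) to give the phenyl acetate of 14 F4. Methanolysis with K2CO3 in MeOH (the ketone is still masked, so base is harmless) returns 14.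

Step 7 (propargylboration of a β,β‑disubstituted enal). Such enals are less reactive and can give lower ee than aryl aldehydes. The fallback sets out from 8 and comes back at 9. Add allenyl-Bpin with achiral diphenyl phosphate to get the C4‑epimeric homopropargylic alcohols F1. Oxidise the allylic alcohol with MnO2 to the alkynyl enone F2, kept neutral and used crude so the β,γ‑alkyne does not slip to the allene. Reduce with (S)-2-methyl-CBS-oxazaborolidine (20 mol%) and catecholborane in toluene at −78 °C (Corey–Bakshi–Shibata reduction, alkenyl as the large group), which returns 9 as the 4R alcohol.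

Step 10 (dithiane removal beside a free, electron‑rich phenol). O‑methylation of the phenol or sluggish hydrolysis are the dangers, and oxidative unmasking is excluded by the phenol. The fallback changes the order of events; it sets out from 9 and comes back at 15. Carboaluminate 9 as in step 9 (12) and quench with I2 at −40 °C to get the (E)-vinyl iodide F5. Unmask the ketone now, with no phenol present (MeI/CaCO3, aq. MeCN), to give the keto vinyl iodide F6. Prepare the benzylic zinc chloride F7 from the aryl chloride F3 (Zn dust, LiCl, THF) and join it to F6 by Negishi coupling (Pd(OAc)2/SPhos, THF, rt; tolerant of the ketone) to give the O‑acetyl target F8. Brief ammonolysis of the aryl acetate (NH3 in MeOH, 0 °C) gives 15 without touching the α‑stereocentre.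

**Further compounds**
F1 | step 7 | (4RS,5E,10R)-6-methyl-10-[2-(3-methylbut-2-en-1-yl)-1,3-dithian-2-yl]undec-5-en-1-yn-4-ol (C4 epimer mixture) | C#CCC(O)/C=C(\C)CCC[C@@H](C)C1(CC=C(C)C)SCCCS1
F2 | step 7 | (5E,10R)-6-methyl-10-[2-(3-methylbut-2-en-1-yl)-1,3-dithian-2-yl]undec-5-en-1-yn-4-one | C#CCC(=O)/C=C(\C)CCC[C@@H](C)C1(CC=C(C)C)SCCCS1
F3 | step 9 | 2-(chloromethyl)-4-methoxy-6-methylphenyl acetate | COc1cc(C)c(OC(C)=O)c(CCl)c1
F4 | step 9 | 2-{(2E,5R,6E,11R)-5-hydroxy-3,7-dimethyl-11-[2-(3-methylbut-2-en-1-yl)-1,3-dithian-2-yl]dodeca-2,6-dien-1-yl}-4-methoxy-6-methylphenyl acetate | COc1cc(C)c(OC(C)=O)c(C/C=C(\C)C[C@@H](O)/C=C(\C)CCC[C@@H](C)C2(CC=C(C)C)SCCCS2)c1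
F5 | step 10 | (1E,4R,5E,10R)-1-iodo-2,6-dimethyl-10-[2-(3-methylbut-2-en-1-yl)-1,3-dithian-2-yl]undeca-1,5-dien-4-ol | I/C=C(\C)C[C@@H](O)/C=C(\C)CCC[C@@H](C)C1(CC=C(C)C)SCCCS1
F6 | step 10 | (6R,10E,12R,14E)-12-hydroxy-15-iodo-2,6,10,14-tetramethylpentadeca-2,10,14-trien-5-one | I/C=C(\C)C[C@@H](O)/C=C(\C)CCC[C@@H](C)C(=O)CC=C(C)C
F7 | step 10 | [2-(acetyloxy)-5-methoxy-3-methylbenzyl]zinc chloride | COc1cc(C)c(OC(C)=O)c(C[Zn]Cl)c1
F8 | step 10 | 2-[(2E,5R,6E,11R)-5-hydroxy-3,7,11,15-tetramethyl-12-oxohexadeca-2,6,14-trien-1-yl]-4-methoxy-6-methylphenyl acetate | COc1cc(C)c(OC(C)=O)c(C/C=C(\C)C[C@@H](O)/C=C(\C)CCC[C@@H](C)C(=O)CC=C(C)C)c1
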